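The constants used here come from no measurement; the flask was simulated.

In a flask run by these steps, an initiator molecule that reacts stands at the same fork at every moment: both ways out use one free monomer and one initiator, so the odds between them stay those of the constants.

free monomer 0.039 M (fed, over 2.5 min); initiator 2.0 mM; time 2.5 min

    free monomer + living end → monomer in chains + living end, rate k1*[living end]*[free monomer] (k1 = 7.2 L mol⁻¹ s⁻¹)
    free monomer + initiator → living end + monomer in chains (k2 = 1.2 L mol⁻¹ s⁻¹)
    free monomer + initiator → spent initiator (k3 = 0.21 L mol⁻¹ s⁻¹)

- average number of monomer units in a chain (chains begun, living or dead) at 2.5 min
- part of the free monomer that has reacted at 2.5 min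

- the average divides the monomer in chains by the number of chains begun, living and dead together
- run time (flask): 2.5 min

Follow that molecule. It begins a chain with the chance 1.2 L mol⁻¹ s⁻¹ over the sum of 1.2 L mol⁻¹ s⁻¹ and 0.21 L mol⁻¹ s⁻¹, which is 85.1%; I call this the chain share, a selectivity. Chains begun are the chain share times the initiator used, so the 2.0 mM charged gives at most 1.70 mM of chains.

Two of us dispute the flask. The first says living ends take up monomer as it arrives, since an end reacts with it 5.11 times as fast as an initiator molecule does by both its ways out together; then the whole 0.039 M sits on those chains, a dp of 22.9. The second answers with times. Even with every chain present, ends halve free monomer in 0.943 min, no small part of the 2.5 min feed, and chain starting, with initiator held at its charge, needs 4.8 min for that halving, longer than the feed. So ends come late. My reckoning sides with the second but stops there, without a figure for the free monomer left.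

The forecast takes the second side, with dp 11.5 (10.5 to 12.5) and c 48% (44% to 52%), holding that “the steadily fed monomer is only about half consumed”.

The simulation gives dp 11.5 and c 48.0%, so the forecast held. Chain growth ran late, the midpoint of its turnover falling at 1.85 min, when it used free monomer 26 times as fast as chain starting. At 2.50 min, with 5.62% of the initiator left, the chain share gives 0.00161 M of chains, and living ends stood at 0.00161 M. The first view has its region in this flask left for 25.0 min: c reaches 100% and dp 22.9.

In the flask with 0.098 M of free monomer, the chain share again allows 1.70 mM of chains, which would mean a dp of 57.6 with the whole charge in them. That flask gives living ends 0.00170 M, c 52.3% and dp 30.0.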